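**Retrosynthetic overview**
- The strategy rests on the pentasubstituted benzene ring (C1 side chain, C2 H, C3 OH, C4 CH3, C5 OH, C6 OAc): O3 and O6 are para, and only O6, next to the side chain, is acetylated.
- Target ⇐ removal of two methoxymethyl (MOM) ethers ⇐ acetylation of the single free phenol (C6) of the benzannulation product.
- Benzene ring (the only ring formed) ⇐ Dötz benzannulation of a β-MOM-oxy alkenyl(MOM-oxy)carbene chromium complex, the terminal alkyne of the side-chain enyne and one CO ligand (bonds C1–C6, C2–C3, C5–C6).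
- Carbene complex ⇐ lithiated (Z)-β-bromo enol ether + Cr(CO)6 (Fischer synthesis) ⇐ allyl alcohol.
- Enyne ⇐ Sonogashira coupling of an enol triflate ⇐ methyl ketone ⇐ methyl (S)-glycidate (source of the stereocentre), then angeloylation.

Key step: step 13

Assumption: the carbene complex carries its enol-ether oxygen cis to the carbene carbon (Z alkene), because only the lithio enol ether with lithium syn to oxygen resists β-elimination; this geometry disappears when C5 becomes aromatic.

**Route**

Step 1
Reactants: 1 allyl alcohol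
Product: 2 3-(methoxymethoxy)prop-1-ene
Conditions: MOMCl, i-Pr2NEt, CH2Cl2, 0 °C → rt
Reagents that add atoms: chloromethyl methyl ether, COCCl
Why: Alkylation of a primary alcohol by the reactive α-chloro ether with an amine as acid scavenger (MOM ether formation).

Step 2
Reactants: 2 3-(methoxymethoxy)prop-1-ene
Product: 3 (Z)-1-(methoxymethoxy)prop-1-ene
Conditions: KOtBu (cat.), DMSO, 60 °C; distilled from the mixture
Reagents that add atoms: none
Why: Base-mediated allyl-to-propenyl ether isomerisation proceeds through the potassium-chelated cis-alkoxyallyl anion and should give the Z enol ether.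

Step 3
Reactants: 3 (Z)-1-(methoxymethoxy)prop-1-ene
Product: 5 (Z)-2-bromo-1-(methoxymethoxy)prop-1-ene, via dibromide 4 (not isolated)
Conditions: Br2, CH2Cl2, −78 °C; then i-Pr2NEt, −78 → 40 °C
Reagents that add atoms: bromine, BrBr
Why: Bromination–dehydrobromination of an enol ether: anti addition to the Z alkene and anti loss of HBr (bromide leaving from the acetal carbon) should place Br and O cis.

Step 4
Reactants: 5 (Z)-2-bromo-1-(methoxymethoxy)prop-1-ene; 6 chromium hexacarbonyl Cr(CO)6
Product: 9 tetramethylammonium pentacarbonyl[(Z)-3-(methoxymethoxy)-2-methylacryloyl]chromate, via vinyllithium 7 (not isolated), via lithium acylchromate 8 (not isolated)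
Conditions: t-BuLi (2 equiv), Et2O, −78 °C; cannulated into Cr(CO)6, THF, −78 → 0 °C; then Me4NBr, H2O
Reagents that add atoms: tetramethylammonium bromide, C[N+](C)(C)C.[Br-]; tert-butyllithium, [Li]C(C)(C)C (lithium kept only in 7 and 8)
Why: Bromine–lithium exchange with retention gives the lithio enol ether with Li syn to oxygen (no anti β-elimination), which adds to a CO ligand as in the Fischer carbene synthesis; cation exchange gives the storable ammonium acylate.

Step 5
Reactants: 9 tetramethylammonium pentacarbonyl[(Z)-3-(methoxymethoxy)-2-methylacryloyl]chromate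
Product: 10 pentacarbonyl[(methoxymethoxy)((Z)-1-(methoxymethoxy)prop-1-en-2-yl)carbene]chromium
Conditions: MOMCl, CH2Cl2, −20 → 0 °C; rapid filtration through Et3N-deactivated silica under argon
Reagents that add atoms: chloromethyl methyl ether, COCCl
Why: O-Alkylation of the ammonium acylmetalate by a hard, highly reactive α-chloro ether completes the Fischer carbene synthesis.

Step 6
Reactants: 11 methyl (S)-glycidate
Product: 12 methyl (S)-2-hydroxy-5-methylhex-4-enoate
Conditions: Me2C=CHMgBr, CuI (cat.), THF, −40 °C; aq. NH4Cl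
Reagents that add atoms: 2-methylprop-1-en-1-ylmagnesium bromide, CC(C)=C[Mg]Br
Why: Copper-catalysed Grignard opening of the glycidate occurs by SN2 attack at the unsubstituted C3, so the C2 stereocentre is untouched and stays (S).

Step 7
Reactants: 12 methyl (S)-2-hydroxy-5-methylhex-4-enoate
Product: 13 methyl (S)-2-[(tert-butyldimethylsilyl)oxy]-5-methylhex-4-enoate
Conditions: TBSCl, imidazole, DMF, rt
Reagents that add atoms: tert-butyldimethylsilyl chloride, CC(C)(C)[Si](C)(C)Cl
Why: Standard silylation of a secondary alcohol, needed to carry the hydroxyl through the organometallic steps.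

Step 8
Reactants: 13 methyl (S)-2-[(tert-butyldimethylsilyl)oxy]-5-methylhex-4-enoate
Product: 15 (S)-3-[(tert-butyldimethylsilyl)oxy]-6-methylhept-5-en-2-one, via N-methoxy-N-methylamide 14 (not isolated)
Conditions: MeNH(OMe)·HCl, i-PrMgCl, THF, −20 °C; then MeMgBr, −20 → 0 °C
Reagents that add atoms: methylmagnesium bromide, C[Mg]Br; N,O-dimethylhydroxylamine hydrochloride, CNOC.Cl (kept only in 14)
Why: Ester aminolysis by the magnesium amide followed by Weinreb ketone synthesis, in which the chelated tetrahedral adduct prevents over-addition and the α-stereocentre is not enolised.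

Step 9
Reactants: 15 (S)-3-[(tert-butyldimethylsilyl)oxy]-6-methylhept-5-en-2-one
Product: 17 (S)-3-[(tert-butyldimethylsilyl)oxy]-6-methylhepta-1,5-dien-2-yl trifluoromethanesulfonate, via potassium enolate 16 (not isolated)
Conditions: KHMDS, THF, −78 °C (ketone added to base); PhNTf2, −78 → −20 °C
Reagents that add atoms: N-phenylbis(trifluoromethanesulfonimide), O=S(=O)(N(c1ccccc1)S(=O)(=O)C(F)(F)F)C(F)(F)F; potassium hexamethyldisilazide, C[Si](C)(C)[N-][Si](C)(C)C.[K+] (potassium kept only in 16)
Why: Kinetic deprotonation takes the unhindered methyl protons and not the silyloxy-shielded methine, so O-triflation gives the terminal enol triflate with the stereocentre intact.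

Step 10
Reactants: 17 (S)-3-[(tert-butyldimethylsilyl)oxy]-6-methylhepta-1,5-dien-2-yl trifluoromethanesulfonate
Product: 18 (S)-tert-butyldimethyl{[6-methyl-2-((trimethylsilyl)ethynyl)hepta-1,5-dien-3-yl]oxy}silane
Conditions: HC≡CSiMe3, Pd(PPh3)4 (cat.), CuI (cat.), i-Pr2NH, THF, rt
Reagents that add atoms: ethynyltrimethylsilane, C#C[Si](C)(C)C
Why: Sonogashira coupling of an alkenyl triflate with a terminal alkyne builds the 2-substituted 1,3-enyne without touching the allylic stereocentre.

Step 11
Reactants: 18 (S)-tert-butyldimethyl{[6-methyl-2-((trimethylsilyl)ethynyl)hepta-1,5-dien-3-yl]oxy}silane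
Product: 19 (S)-2-ethynyl-6-methylhepta-1,5-dien-3-ol
Conditions: TBAF, THF, 0 °C → rt
Reagents that add atoms: none
Why: Fluoride cleaves both the alkynyl C–Si bond and the O–Si bond in one operation.

Step 12
Reactants: 19 (S)-2-ethynyl-6-methylhepta-1,5-dien-3-ol; 20 angelic acid
Product: 22 (S)-2-ethynyl-6-methylhepta-1,5-dien-3-yl (Z)-2-methylbut-2-enoate, via mixed anhydride 21 (not isolated)
Conditions: 20, 2,4,6-trichlorobenzoyl chloride, Et3N, toluene, rt; then 19, 75 °C (no DMAP)
Reagents that add atoms: 2,4,6-trichlorobenzoyl chloride, O=C(Cl)c1c(Cl)cc(Cl)cc1Cl (kept only in 21)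
Why: Yamaguchi-type mixed-anhydride esterification: the alcohol attacks the unhindered angeloyl carbonyl, the absence of a nucleophilic catalyst should keep the Z geometry, and the carbinol C–O bond is not broken, so (S) is retained.

Step 13
Reactants: 10 pentacarbonyl[(methoxymethoxy)((Z)-1-(methoxymethoxy)prop-1-en-2-yl)carbene]chromium; 22 (S)-2-ethynyl-6-methylhepta-1,5-dien-3-yl (Z)-2-methylbut-2-enoate
Product: 24 (S)-2-[2-hydroxy-3,5-bis(methoxymethoxy)-4-methylphenyl]-6-methylhepta-1,5-dien-3-yl (Z)-2-methylbut-2-enoate, via tricarbonylchromium arene complex 23 (not isolated)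
Conditions: 10 (1.3 equiv), degassed THF (0.05 M), 55 °C, argon; then air, Et2O, rt
Reagents that add atoms: none
Why: Dötz benzannulation: loss of one CO from zerovalent chromium (eased by the cis enol-ether oxygen, which can occupy the vacant site) lets the alkyne of 22 insert into the Cr=C bond with its CH terminus on the former carbene carbon (C2–C3), and CO then migrates to the new carbene carbon (C1–C6) to give a chromium-bound dienylketene. The benzene ring, the only ring formed, closes by 6π electrocyclisation between the ketene carbon and the enol-ether β-carbon (C5–C6), and tautomerisation gives the C6 phenol as its Cr(CO)3 complex 23, which air demetalates. The closest known reaction type is the benzannulation of alkenyl(alkoxy)carbene chromium complexes with terminal alkynes and 2-substituted 1,3-enynes. No stereocentre is formed, and the carbinol centre of 22 is not touched under these neutral conditions. The step needs regioselective insertion, secured sterically because the substituted alkyne carbon avoids the carbene carbon and so ends at C1 next to the CO-derived C6, and it needs CO insertion to outrun five-membered-ring formation, for which an oxygen donor at the β-carbon (weaker than nitrogen) and THF are chosen. The enol-ether geometry of 10 does not matter for the product because C5 becomes aromatic, and the only free hydroxyl formed is the one at C6.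

Step 14
Reactants: 24 (S)-2-[2-hydroxy-3,5-bis(methoxymethoxy)-4-methylphenyl]-6-methylhepta-1,5-dien-3-yl (Z)-2-methylbut-2-enoate
Product: 25 (S)-2-[2-acetoxy-3,5-bis(methoxymethoxy)-4-methylphenyl]-6-methylhepta-1,5-dien-3-yl (Z)-2-methylbut-2-enoate
Conditions: Ac2O, pyridine, DMAP (cat.), CH2Cl2, 0 °C
Reagents that add atoms: acetic anhydride, CC(=O)OC(C)=O
Why: Acylation of the only free hydroxyl in the molecule, so no differentiation of the three phenolic oxygens is required.

Step 15
Reactants: 25 (S)-2-[2-acetoxy-3,5-bis(methoxymethoxy)-4-methylphenyl]-6-methylhepta-1,5-dien-3-yl (Z)-2-methylbut-2-enoate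
Product: 26 (S)-2-(2-acetoxy-3,5-dihydroxy-4-methylphenyl)-6-methylhepta-1,5-dien-3-yl (Z)-2-methylbut-2-enoate
Conditions: ZnBr2, n-PrSH, CH2Cl2, 0 °C, short reaction time; pH 6 buffer work-up
Reagents that add atoms: none
Why: Lewis-acid-assisted cleavage of the aryl MOM acetals with thiol capture of the methoxymethyl cation is non-basic and brief, which should spare the aryl acetate (no O6→O5 migration), the allylic angelate and both alkenes.

**Compound list**
1 | allyl alcohol | C=CCO | starting material
2 | 3-(methoxymethoxy)prop-1-ene | C=CCOCOC | intermediate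
3 | (Z)-1-(methoxymethoxy)prop-1-ene | C/C=C\OCOC | intermediate
4 | 1,2-dibromo-1-(methoxymethoxy)propane (diastereomer mixture) | CC(Br)C(Br)OCOC | intermediate
5 | (Z)-2-bromo-1-(methoxymethoxy)prop-1-ene | Br/C(C)=C\OCOC | intermediate
6 | chromium hexacarbonyl, Cr(CO)6 | O=C=[Cr](=C=O)(=C=O)(=C=O)(=C=O)=C=O | starting material
7 | (E)-[1-(methoxymethoxy)prop-1-en-2-yl]lithium (Li syn to O) | [Li]/C(C)=C\OCOC | intermediate
8 | lithium pentacarbonyl[(Z)-3-(methoxymethoxy)-2-methylacryloyl]chromate | [Li+].[O-]C(=[Cr](=C=O)(=C=O)(=C=O)(=C=O)=C=O)/C(C)=C\OCOC | intermediate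
9 | tetramethylammonium pentacarbonyl[(Z)-3-(methoxymethoxy)-2-methylacryloyl]chromate | C[N+](C)(C)C.[O-]C(=[Cr](=C=O)(=C=O)(=C=O)(=C=O)=C=O)/C(C)=C\OCOC | intermediate
10 | pentacarbonyl[(methoxymethoxy)((Z)-1-(methoxymethoxy)prop-1-en-2-yl)carbene]chromium | COCOC(=[Cr](=C=O)(=C=O)(=C=O)(=C=O)=C=O)/C(C)=C\OCOC | intermediate
11 | methyl (S)-glycidate | COC(=O)[C@@H]1CO1 | starting material
12 | methyl (S)-2-hydroxy-5-methylhex-4-enoate | COC(=O)[C@@H](O)CC=C(C)C | intermediate
13 | methyl (S)-2-[(tert-butyldimethylsilyl)oxy]-5-methylhex-4-enoate | COC(=O)[C@@H](O[Si](C)(C)C(C)(C)C)CC=C(C)C | intermediate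
14 | (S)-2-[(tert-butyldimethylsilyl)oxy]-N-methoxy-N,5-dimethylhex-4-enamide | CON(C)C(=O)[C@@H](O[Si](C)(C)C(C)(C)C)CC=C(C)C | intermediate
15 | (S)-3-[(tert-butyldimethylsilyl)oxy]-6-methylhept-5-en-2-one | CC(=O)[C@@H](O[Si](C)(C)C(C)(C)C)CC=C(C)C | intermediate
16 | potassium (S)-3-[(tert-butyldimethylsilyl)oxy]-6-methylhepta-1,5-dien-2-olate | [K+].[O-]C(=C)[C@@H](O[Si](C)(C)C(C)(C)C)CC=C(C)C | intermediate
17 | (S)-3-[(tert-butyldimethylsilyl)oxy]-6-methylhepta-1,5-dien-2-yl trifluoromethanesulfonate | C=C(OS(=O)(=O)C(F)(F)F)[C@@H](O[Si](C)(C)C(C)(C)C)CC=C(C)C | intermediate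
18 | (S)-tert-butyldimethyl{[6-methyl-2-((trimethylsilyl)ethynyl)hepta-1,5-dien-3-yl]oxy}silane | C=C(C#C[Si](C)(C)C)[C@@H](O[Si](C)(C)C(C)(C)C)CC=C(C)C | intermediate
19 | (S)-2-ethynyl-6-methylhepta-1,5-dien-3-ol | C#CC(=C)[C@@H](O)CC=C(C)C | intermediate
20 | angelic acid, (Z)-2-methylbut-2-enoic acid | C/C=C(/C)C(=O)O | starting material
21 | (Z)-2-methylbut-2-enoic 2,4,6-trichlorobenzoic anhydride | C/C=C(/C)C(=O)OC(=O)c1c(Cl)cc(Cl)cc1Cl | intermediate
22 | (S)-2-ethynyl-6-methylhepta-1,5-dien-3-yl (Z)-2-methylbut-2-enoate | C#CC(=C)[C@H](CC=C(C)C)OC(=O)/C(C)=C\C | intermediate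
23 | tricarbonyl(η6-arene)chromium complex of 24 | C=C(c1cc(OCOC)c(C)c(OCOC)c1O)[C@H](CC=C(C)C)OC(=O)/C(C)=C\C.O=C=[Cr](=C=O)=C=O | intermediate
24 | (S)-2-[2-hydroxy-3,5-bis(methoxymethoxy)-4-methylphenyl]-6-methylhepta-1,5-dien-3-yl (Z)-2-methylbut-2-enoate | C=C(c1cc(OCOC)c(C)c(OCOC)c1O)[C@H](CC=C(C)C)OC(=O)/C(C)=C\C | intermediate
25 | (S)-2-[2-acetoxy-3,5-bis(methoxymethoxy)-4-methylphenyl]-6-methylhepta-1,5-dien-3-yl (Z)-2-methylbut-2-enoate | C=C(c1cc(OCOC)c(C)c(OCOC)c1OC(C)=O)[C@H](CC=C(C)C)OC(=O)/C(C)=C\C | intermediate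
26 | (S)-2-(2-acetoxy-3,5-dihydroxy-4-methylphenyl)-6-methylhepta-1,5-dien-3-yl (Z)-2-methylbut-2-enoate | C=C(c1cc(O)c(C)c(O)c1OC(C)=O)[C@H](CC=C(C)C)OC(=O)/C(C)=C\C | target

**Step count**
Total: 15 steps. Longest linear sequence: 10 steps (steps 6–15, from methyl (S)-glycidate); the carbene branch (steps 1–5) joins at step 13.

**Steps most likely to fail**

1. Step 13. The β-oxygen donor may let the vinylcarbene intermediate cyclise before CO insertion, or the alkyne may insert repeatedly, so the phenol is not formed cleanly. The fallback makes the C1–vinyl bond by Suzuki–Miyaura coupling on a preformed arene; it sets out from 17 and comes back at 25.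
 - Arene part: commercial 2,4-dihydroxy-3-methylbenzaldehyde is protected (NaH, MOMCl, DMF) to 2,4-bis(methoxymethoxy)-3-methylbenzaldehyde F1. Baeyer–Villiger oxidation (mCPBA, CH2Cl2) and methanolysis of the formate (K2CO3, MeOH) should give 2,4-bis(methoxymethoxy)-3-methylphenol F2. Bromination ortho to the hydroxyl (NBS, cat. i-Pr2NH, CH2Cl2, 0 °C) should give 6-bromo-2,4-bis(methoxymethoxy)-3-methylphenol F3. Acetylation (Ac2O, pyridine) gives 6-bromo-2,4-bis(methoxymethoxy)-3-methylphenyl acetate F4, and Miyaura borylation (B2pin2, PdCl2(dppf), KOAc, dioxane, 80 °C) gives 2,4-bis(methoxymethoxy)-3-methyl-6-(4,4,5,5-tetramethyl-1,3,2-dioxaborolan-2-yl)phenyl acetate F5.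
 - Side-chain part: 17 is desilylated (HF·pyridine, THF, 0 °C) to (S)-3-hydroxy-6-methylhepta-1,5-dien-2-yl trifluoromethanesulfonate F6, which is esterified with 21 as in step 12 to (S)-6-methyl-2-(((trifluoromethyl)sulfonyl)oxy)hepta-1,5-dien-3-yl (Z)-2-methylbut-2-enoate F7.
 - Coupling of F5 with F7 (Pd(PPh3)4, K3PO4, dioxane, 60 °C) should give 25, and step 15 follows.

2. Step 4. β-Elimination of lithium methoxymethoxide from the lithiated enol ether (to propyne), or deprotonation at C1, may outrun capture by the sparingly soluble Cr(CO)6. The fallback reverses the polarity (nucleophilic chromium, electrophilic acyl unit); it sets out from 6 and comes back at 24.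
 - 6 is reduced with potassium graphite KC8 (THF, −78 °C) to dipotassium pentacarbonylchromate K2[Cr(CO)5] F8, with chromium in the minus-two oxidation state.
 - Commercial ethyl 2-formylpropanoate is O-alkylated (NaH, MOMCl, THF) to ethyl (E)-3-(methoxymethoxy)-2-methylacrylate F9, saponified (KOH, EtOH/H2O) to potassium (E)-3-(methoxymethoxy)-2-methylacrylate F10, and converted with oxalyl chloride (hexane, 0 °C, no free HCl) into (E)-3-(methoxymethoxy)-2-methylacryloyl chloride F11.
 - F11 is added to F8 (THF, −78 → 0 °C), and cation exchange with Me4NBr should give tetramethylammonium pentacarbonyl[(E)-3-(methoxymethoxy)-2-methylacryloyl]chromate F12.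
 - Alkylation as in step 5 gives pentacarbonyl[(methoxymethoxy)((E)-1-(methoxymethoxy)prop-1-en-2-yl)carbene]chromium F13. Under the conditions of step 13 with 22 it should converge on 24, because the enol-ether geometry is lost on aromatisation.

3. Step 12. The activated angeloyl unit may isomerise to the E (tigloyl) geometry by reversible conjugate addition of chloride or amine during acylation. The fallback builds the Z alkene after the ester bond; it sets out from 19 and comes back at 22.
 - 19 is esterified with the known 2-[bis(2,2,2-trifluoroethoxy)phosphoryl]propanoic acid (DCC, cat. DMAP, CH2Cl2) to (S)-2-ethynyl-6-methylhepta-1,5-dien-3-yl 2-[bis(2,2,2-trifluoroethoxy)phosphoryl]propanoate F14.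
 - Still–Gennari olefination (KHMDS, 18-crown-6, THF, −78 °C, then acetaldehyde) should give the Z trisubstituted ester 22.

**Further compounds**
F1 | step 13 | 2,4-bis(methoxymethoxy)-3-methylbenzaldehyde | COCOc1ccc(C=O)c(OCOC)c1C
F2 | step 13 | 2,4-bis(methoxymethoxy)-3-methylphenol | COCOc1ccc(O)c(OCOC)c1C
F3 | step 13 | 6-bromo-2,4-bis(methoxymethoxy)-3-methylphenol | COCOc1cc(Br)c(O)c(OCOC)c1C
F4 | step 13 | 6-bromo-2,4-bis(methoxymethoxy)-3-methylphenyl acetate | COCOc1cc(Br)c(OC(C)=O)c(OCOC)c1C
F5 | step 13 | 2,4-bis(methoxymethoxy)-3-methyl-6-(4,4,5,5-tetramethyl-1,3,2-dioxaborolan-2-yl)phenyl acetate | COCOc1cc(B2OC(C)(C)C(C)(C)O2)c(OC(C)=O)c(OCOC)c1C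
F6 | step 13 | (S)-3-hydroxy-6-methylhepta-1,5-dien-2-yl trifluoromethanesulfonate | C=C(OS(=O)(=O)C(F)(F)F)[C@@H](O)CC=C(C)C
F7 | step 13 | (S)-6-methyl-2-(((trifluoromethyl)sulfonyl)oxy)hepta-1,5-dien-3-yl (Z)-2-methylbut-2-enoate | C=C(OS(=O)(=O)C(F)(F)F)[C@H](CC=C(C)C)OC(=O)/C(C)=C\C
F8 | step 4 | dipotassium pentacarbonylchromate, K2[Cr(CO)5] | [K+].[K+].O=C=[Cr-2](=C=O)(=C=O)(=C=O)=C=O
F9 | step 4 | ethyl (E)-3-(methoxymethoxy)-2-methylacrylate | CCOC(=O)/C(C)=C/OCOC
F10 | step 4 | potassium (E)-3-(methoxymethoxy)-2-methylacrylate | [K+].[O-]C(=O)/C(C)=C/OCOC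
F11 | step 4 | (E)-3-(methoxymethoxy)-2-methylacryloyl chloride | O=C(Cl)/C(C)=C/OCOC
F12 | step 4 | tetramethylammonium pentacarbonyl[(E)-3-(methoxymethoxy)-2-methylacryloyl]chromate | C[N+](C)(C)C.[O-]C(=[Cr](=C=O)(=C=O)(=C=O)(=C=O)=C=O)/C(C)=C/OCOC
F13 | step 4 | pentacarbonyl[(methoxymethoxy)((E)-1-(methoxymethoxy)prop-1-en-2-yl)carbene]chromium | COCOC(=[Cr](=C=O)(=C=O)(=C=O)(=C=O)=C=O)/C(C)=C/OCOC
F14 | step 12 | (S)-2-ethynyl-6-methylhepta-1,5-dien-3-yl 2-[bis(2,2,2-trifluoroethoxy)phosphoryl]propanoate | C#CC(=C)[C@H](CC=C(C)C)OC(=O)C(C)P(=O)(OCC(F)(F)F)OCC(F)(F)F
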